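## Retrosynthetic overview

- The target is a (2R,3R)-trans-2-aryl-3-hydroxymethyl-2,3-dihydro-1,4-benzodioxine (O1–C2(aryl)–C3(CH2OH)–O4, OMe at C5, (E)-propenal at C7). Desilylation and a Wittig C=C disconnection lead back to aldehyde 12.
- Key disconnection: the bond between C2 of the dioxane ring and C1′ of the pendant ring, made by a Friedel–Crafts C-arylation (aryl C-glycosylation type) of lactol 9 with phenol 11.
- Enabling feature: C2 is an O1-bound carbon at the aldehyde oxidation level (hemiacetal → oxocarbenium ion), and it sits para to the free 4′-OH of the 3-methoxy-4,5-dioxygenated ring. That para position is the only unblocked nucleophilic site of a 2,6-dioxygenated phenol, and the same 4′-OH lets the C2–O1 bond reopen as a p-quinone methide, which funnels material to the trans isomer.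
- Lactol 9 comes from aryl lactone 6 (DIBAL-H). Lactone 6 comes from 5-hydroxyvanillin and triflate 3 (from methyl L-glycerate) by SN2 with inversion, which sets C3, followed by lactonisation.
- Ring order: both benzene rings are bought. The dioxane ring is closed in step 3 (O4–C3 by SN2, then O1–C2 by lactonisation) and carried through the key step; no ring is made afterwards.

Key step: step 7

Remark on the chemistry: positions are numbered as in 2,3-dihydro-1,4-benzodioxine (O1, C2, C3, O4, C5–C8), and primed numbers refer to the pendant aryl ring. Lactols 8 and 9 are assumed to be mixtures of C2 epimers in equilibrium with the ring-opened hydroxy aldehyde, which is of no consequence because C2 becomes planar in step 7.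

## Route

Step 1
Reactants: 1 methyl (S)-2,3-dihydroxypropanoate (methyl L-glycerate)
Product: 2 methyl (S)-2-hydroxy-3-[(triisopropylsilyl)oxy]propanoate
Conditions: TIPSCl (1.05 equiv), imidazole, CH2Cl2, 0 °C → rt
Reagents that add atoms: triisopropylsilyl chloride, CC(C)[Si](Cl)(C(C)C)C(C)C
Why: Silyl ether formation with the bulky TIPS chloride should be selective for the unhindered primary hydroxyl over the secondary α-hydroxy ester hydroxyl; the stereocentre is not touched.

Step 2
Reactants: 2 methyl (S)-2-hydroxy-3-[(triisopropylsilyl)oxy]propanoate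
Product: 3 methyl (S)-3-[(triisopropylsilyl)oxy]-2-[(trifluoromethylsulfonyl)oxy]propanoate
Conditions: Tf2O, 2,6-lutidine, CH2Cl2, −78 °C; used crude
Reagents that add atoms: trifluoromethanesulfonic anhydride, O=S(=O)(OS(=O)(=O)C(F)(F)F)C(F)(F)F
Why: O-Sulfonylation (triflate formation) at low temperature with a hindered base proceeds with retention at C2 and gives an α-carbonyl triflate that is a very good SN2 electrophile.

Step 3
Reactants: 4 3,4-dihydroxy-5-methoxybenzaldehyde (5-hydroxyvanillin); 3 methyl (S)-3-[(triisopropylsilyl)oxy]-2-[(trifluoromethylsulfonyl)oxy]propanoate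
Product: 6 (3R)-5-methoxy-2-oxo-3-{[(triisopropylsilyl)oxy]methyl}-2,3-dihydro-1,4-benzodioxine-7-carbaldehyde, via hydroxy ester 5 (not isolated)
Conditions: K2CO3 (1.0 equiv), MeCN, 0 °C → rt; then TsOH·H2O (cat.), toluene, 80 °C
Reagents that add atoms: none
Why: In this Williamson ether synthesis the 4-OH para to the formyl group is the more acidic hydroxyl, so its phenoxide should displace the α-triflate by SN2 with inversion [(S) → (R)], which sets C3, and acid-catalysed lactonisation by the neighbouring 3-OH then closes the six-membered aryl lactone with loss of methanol.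

Step 4
Reactants: 6 (3R)-5-methoxy-2-oxo-3-{[(triisopropylsilyl)oxy]methyl}-2,3-dihydro-1,4-benzodioxine-7-carbaldehyde
Product: 7 (3R)-7-(1,3-dioxolan-2-yl)-5-methoxy-3-{[(triisopropylsilyl)oxy]methyl}-1,4-benzodioxin-2(3H)-one
Conditions: TMSOCH2CH2OTMS, TMSOTf (cat.), CH2Cl2, −78 → −20 °C
Reagents that add atoms: 1,2-bis(trimethylsilyloxy)ethane, C[Si](C)(C)OCCO[Si](C)(C)C
Why: Aprotic acetalisation of the aryl aldehyde with the bis-silyl ether of ethylene glycol masks the formyl group without opening the transesterification-prone aryl lactone or touching C3.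

Step 5
Reactants: 7 (3R)-7-(1,3-dioxolan-2-yl)-5-methoxy-3-{[(triisopropylsilyl)oxy]methyl}-1,4-benzodioxin-2(3H)-one
Product: 9 (3R)-2-hydroxy-5-methoxy-3-{[(triisopropylsilyl)oxy]methyl}-2,3-dihydro-1,4-benzodioxine-7-carbaldehyde (mixture of C2 epimers), via dioxolane lactol 8 (not isolated)
Conditions: DIBAL-H (1.1 equiv), CH2Cl2, −78 °C; then 1 M HCl, THF, rt
Reagents that add atoms: water, O
Why: DIBAL-H reduction of a lactone stops at the lactol because the cyclic aluminium hemiacetal is stable at −78 °C, and the acidic work-up then hydrolyses the electron-rich aryl dioxolane (acetal hydrolysis) while C3 and the TIPS ether are unaffected.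

Step 6
Reactants: 10 3-methoxybenzene-1,2-diol (3-methoxycatechol)
Product: 11 2-methoxy-6-[(triisopropylsilyl)oxy]phenol
Conditions: TIPSCl (1.0 equiv), imidazole, DMF, 0 °C → rt
Reagents that add atoms: triisopropylsilyl chloride, CC(C)[Si](Cl)(C(C)C)C(C)C
Why: In this silylation the bulky TIPS group should go to the outer hydroxyl, which has one ortho neighbour and is the hydrogen-bond donor, rather than to the central hydroxyl flanked by OH and OMe, and silyl migration between the adjacent oxygens would lead to the same less crowded isomer.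

Step 7
Reactants: 9 (3R)-2-hydroxy-5-methoxy-3-{[(triisopropylsilyl)oxy]methyl}-2,3-dihydro-1,4-benzodioxine-7-carbaldehyde; 11 2-methoxy-6-[(triisopropylsilyl)oxy]phenol
Product: 12 (2R,3R)-2-{4-hydroxy-3-methoxy-5-[(triisopropylsilyl)oxy]phenyl}-5-methoxy-3-{[(triisopropylsilyl)oxy]methyl}-2,3-dihydro-1,4-benzodioxine-7-carbaldehyde
Conditions: 11 (1.1 equiv), BF3·OEt2 (0.3 equiv), 4 Å MS, CH2Cl2, −30 → 0 °C
Reagents that add atoms: none
Why: BF3 ionises the hemiacetal C2–OH of 9 to the aryloxy-stabilised cyclic oxocarbenium ion (O1=C2+), which is attacked by C4 of phenol 11, the position para to the free hydroxyl and the only activated site not flanked by the OMe or the bulky OTIPS group (an O-aryl acetal formed first is hindered and reverts), and loss of the proton gives 12. The closest known reaction type is the Lewis-acid Friedel–Crafts aryl C-glycosylation of lactols and glycosyl acetates with phenols, as also used for flavans from 2-chromanols. No ring is closed on this direct path; if 9 reacts through its ring-opened hydroxy-aldehyde tautomer (hydroxyalkylation), the resulting p-hydroxybenzyl cation/p-quinone methide is closed again by the catechol hydroxyl in a 6-exo-trig 1,6-oxa-addition, the ring closure of the presumed biosynthesis of benzodioxane neolignans. The new stereocentre C2 is controlled by the C3 stereocentre: attack anti to the CH2OTIPS group gives the 2,3-trans isomer kinetically, and because the C2–O1 bond of the product can reopen through the p-quinone methide (free 4′-OH), any cis isomer should drain to the diequatorial trans compound, so C2 becomes R. The step needs C- over O-arylation, para regioselectivity, mono-arylation and retention at C3; these are secured by the blocked ortho positions of 11, by about one equivalent of 11 at low temperature, and by the absence of base (no enol ether formation at C3), while the aryl aldehyde, deactivated by its para oxygen, should stay a spectator.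

Step 8
Reactants: 12 (2R,3R)-2-{4-hydroxy-3-methoxy-5-[(triisopropylsilyl)oxy]phenyl}-5-methoxy-3-{[(triisopropylsilyl)oxy]methyl}-2,3-dihydro-1,4-benzodioxine-7-carbaldehyde
Product: 13 (E)-3-[(2R,3R)-2-{4-hydroxy-3-methoxy-5-[(triisopropylsilyl)oxy]phenyl}-5-methoxy-3-{[(triisopropylsilyl)oxy]methyl}-2,3-dihydro-1,4-benzodioxin-7-yl]prop-2-enal
Conditions: Ph3P=CHCHO (1.3 equiv), toluene, 80 °C
Reagents that add atoms: (triphenylphosphoranylidene)acetaldehyde, O=CC=P(c1ccccc1)(c1ccccc1)c1ccccc1
Why: Wittig olefination with the stabilised formylmethylene ylide should convert the aryl aldehyde into the (E)-enal under neutral conditions that leave the hindered phenol, both silyl ethers and both stereocentres untouched.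

Step 9
Reactants: 13 (E)-3-[(2R,3R)-2-{4-hydroxy-3-methoxy-5-[(triisopropylsilyl)oxy]phenyl}-5-methoxy-3-{[(triisopropylsilyl)oxy]methyl}-2,3-dihydro-1,4-benzodioxin-7-yl]prop-2-enal
Product: 14 (E)-3-[(2R,3R)-2-(3,4-dihydroxy-5-methoxyphenyl)-3-(hydroxymethyl)-5-methoxy-2,3-dihydro-1,4-benzodioxin-7-yl]prop-2-enal (CNP0103768.1)
Conditions: TBAF (3 equiv), AcOH (3 equiv), THF, 0 °C → rt, argon
Reagents that add atoms: none
Why: Fluoride-mediated desilylation buffered with acetic acid should cleave the aryl and the primary alkyl TIPS ethers in one operation without base-induced damage to the enal or the air-sensitive catechol, and neither stereocentre is involved.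

## Compound list

1 | methyl (S)-2,3-dihydroxypropanoate | COC(=O)[C@@H](O)CO | starting material
2 | methyl (S)-2-hydroxy-3-[(triisopropylsilyl)oxy]propanoate | COC(=O)[C@@H](O)CO[Si](C(C)C)(C(C)C)C(C)C | intermediate
3 | methyl (S)-3-[(triisopropylsilyl)oxy]-2-[(trifluoromethylsulfonyl)oxy]propanoate | COC(=O)[C@@H](OS(=O)(=O)C(F)(F)F)CO[Si](C(C)C)(C(C)C)C(C)C | intermediate
4 | 3,4-dihydroxy-5-methoxybenzaldehyde | COc1cc(C=O)cc(O)c1O | starting material
5 | methyl (R)-2-(4-formyl-2-hydroxy-6-methoxyphenoxy)-3-[(triisopropylsilyl)oxy]propanoate | COC(=O)[C@H](Oc1c(O)cc(C=O)cc1OC)CO[Si](C(C)C)(C(C)C)C(C)C | intermediate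
6 | (3R)-5-methoxy-2-oxo-3-{[(triisopropylsilyl)oxy]methyl}-2,3-dihydro-1,4-benzodioxine-7-carbaldehyde | COc1cc(C=O)cc2OC(=O)[C@@H](CO[Si](C(C)C)(C(C)C)C(C)C)Oc12 | intermediate
7 | (3R)-7-(1,3-dioxolan-2-yl)-5-methoxy-3-{[(triisopropylsilyl)oxy]methyl}-1,4-benzodioxin-2(3H)-one | COc1cc(C3OCCO3)cc2OC(=O)[C@@H](CO[Si](C(C)C)(C(C)C)C(C)C)Oc12 | intermediate
8 | (3R)-7-(1,3-dioxolan-2-yl)-5-methoxy-3-{[(triisopropylsilyl)oxy]methyl}-2,3-dihydro-1,4-benzodioxin-2-ol | COc1cc(C3OCCO3)cc2OC(O)[C@@H](CO[Si](C(C)C)(C(C)C)C(C)C)Oc12 | intermediate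
9 | (3R)-2-hydroxy-5-methoxy-3-{[(triisopropylsilyl)oxy]methyl}-2,3-dihydro-1,4-benzodioxine-7-carbaldehyde | COc1cc(C=O)cc2OC(O)[C@@H](CO[Si](C(C)C)(C(C)C)C(C)C)Oc12 | intermediate
10 | 3-methoxybenzene-1,2-diol | COc1cccc(O)c1O | starting material
11 | 2-methoxy-6-[(triisopropylsilyl)oxy]phenol | COc1cccc(O[Si](C(C)C)(C(C)C)C(C)C)c1O | intermediate
12 | (2R,3R)-2-{4-hydroxy-3-methoxy-5-[(triisopropylsilyl)oxy]phenyl}-5-methoxy-3-{[(triisopropylsilyl)oxy]methyl}-2,3-dihydro-1,4-benzodioxine-7-carbaldehyde | COc1cc([C@H]2Oc3cc(C=O)cc(OC)c3O[C@@H]2CO[Si](C(C)C)(C(C)C)C(C)C)cc(O[Si](C(C)C)(C(C)C)C(C)C)c1O | intermediate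
13 | (E)-3-[(2R,3R)-2-{4-hydroxy-3-methoxy-5-[(triisopropylsilyl)oxy]phenyl}-5-methoxy-3-{[(triisopropylsilyl)oxy]methyl}-2,3-dihydro-1,4-benzodioxin-7-yl]prop-2-enal | COc1cc([C@H]2Oc3cc(/C=C/C=O)cc(OC)c3O[C@@H]2CO[Si](C(C)C)(C(C)C)C(C)C)cc(O[Si](C(C)C)(C(C)C)C(C)C)c1O | intermediate
14 | (E)-3-[(2R,3R)-2-(3,4-dihydroxy-5-methoxyphenyl)-3-(hydroxymethyl)-5-methoxy-2,3-dihydro-1,4-benzodioxin-7-yl]prop-2-enal | COc1cc([C@H]2Oc3cc(/C=C/C=O)cc(OC)c3O[C@@H]2CO)cc(O)c1O | target

## Summary

Total step count: 9. Longest linear sequence: 8 steps (steps 1–5 and 7–9, from 1).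

Steps most likely to fail:

**Step 7 (key step).** The oxocarbenium ion may lose the C3 proton to give the enol ether (erosion of configuration at C3). The benzylic C2–O1 bond of the product may reopen and capture a second molecule of phenol (over-arylation). The facial selectivity at C2 may also be incomplete if equilibration is slow. Fallback (known chemistry of arylglycerol β-aryl ethers), setting out from 7 and 11 and coming back to the route at 12: the C2–C1′ bond is made by carbonyl addition and the ring is closed afterwards. Lactone 7 is reduced as in step 5 but worked up with Rochelle salt, so that dioxolane lactol 8 is isolated. Phenol 11 is brominated para to the hydroxyl (NBS, MeCN, 0 °C) to 4-bromo-2-methoxy-6-[(triisopropylsilyl)oxy]phenol F1. Under acidic conditions that exclude silyl migration (ethyl vinyl ether, PPTS, CH2Cl2), F1 is converted into 5-bromo-2-(1-ethoxyethoxy)-1-methoxy-3-[(triisopropylsilyl)oxy]benzene F2. Bromine–lithium exchange (n-BuLi, THF, −78 °C) and addition of the aryllithium (2.2 equiv) to 8, which reacts through its ring-opened aldehyde, should give the 1-aryl-2-aryloxypropane-1,3-diol derivative F3 as a mixture of carbinol epimers. PPTS in wet acetone (removal of the ethoxyethyl and dioxolane groups) followed by cat. TsOH in CH2Cl2 should then close the dioxane ring through the p-quinone methide under thermodynamic control to trans-12.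

**Step 3.** With the hindered secondary triflate, alkylation may also take place at the less acidic but less crowded 3-OH (loss of site selectivity). The triflate may undergo E2 elimination, and the α-aryloxy ester may epimerise under base. Fallback, setting out from 3 and coming back at 5 (and from there at 6 as in step 3): the site of etherification is fixed by using commercial 5-bromovanillin (3-bromo-4-hydroxy-5-methoxybenzaldehyde), which has a single hydroxyl, in place of 4. Alkylation with 3 (K2CO3, MeCN, 0 °C → rt) should give methyl (R)-2-(2-bromo-4-formyl-6-methoxyphenoxy)-3-[(triisopropylsilyl)oxy]propanoate F4. Miyaura borylation (B2pin2, Pd(dppf)Cl2, KOAc, dioxane, 80 °C) would give the pinacol boronate F5, and mild oxidation (NaBO3·4H2O, THF/H2O, rt) would deliver phenol 5, which is lactonised with cat. TsOH to 6.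

**Step 8.** The product enal may react again with the ylide (over-homologation to the dienal), and the electron-rich aldehyde may be consumed only slowly. Fallback, setting out from 12 and coming back at 13: a two-step homologation through the nitrile. Horner–Wadsworth–Emmons reaction with diethyl (cyanomethyl)phosphonate (LiCl, DBU, MeCN, rt) should give the (E)-cinnamonitrile F6. Any O→O silyl migration under the base would be of no consequence, since both silyl groups fall in step 9. DIBAL-H (2.2 equiv, CH2Cl2, −78 °C; then cold 1 M HCl) would reduce the nitrile to the aldimine, which hydrolyses to enal 13.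

## Further compounds

F1 | step 7 | 4-bromo-2-methoxy-6-[(triisopropylsilyl)oxy]phenol | COc1cc(Br)cc(O[Si](C(C)C)(C(C)C)C(C)C)c1O
F2 | step 7 | 5-bromo-2-(1-ethoxyethoxy)-1-methoxy-3-[(triisopropylsilyl)oxy]benzene | COc1cc(Br)cc(O[Si](C(C)C)(C(C)C)C(C)C)c1OC(C)OCC
F3 | step 7 | (2R)-2-[4-(1,3-dioxolan-2-yl)-2-hydroxy-6-methoxyphenoxy]-1-{4-(1-ethoxyethoxy)-3-methoxy-5-[(triisopropylsilyl)oxy]phenyl}-3-[(triisopropylsilyl)oxy]propan-1-ol | COc1cc(C(O)[C@@H](CO[Si](C(C)C)(C(C)C)C(C)C)Oc2c(O)cc(C3OCCO3)cc2OC)cc(O[Si](C(C)C)(C(C)C)C(C)C)c1OC(C)OCC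
F4 | step 3 | methyl (R)-2-(2-bromo-4-formyl-6-methoxyphenoxy)-3-[(triisopropylsilyl)oxy]propanoate | COC(=O)[C@H](Oc1c(Br)cc(C=O)cc1OC)CO[Si](C(C)C)(C(C)C)C(C)C
F5 | step 3 | methyl (R)-2-[4-formyl-2-methoxy-6-(4,4,5,5-tetramethyl-1,3,2-dioxaborolan-2-yl)phenoxy]-3-[(triisopropylsilyl)oxy]propanoate | COC(=O)[C@H](Oc1c(B2OC(C)(C)C(C)(C)O2)cc(C=O)cc1OC)CO[Si](C(C)C)(C(C)C)C(C)C
F6 | step 8 | (E)-3-[(2R,3R)-2-{4-hydroxy-3-methoxy-5-[(triisopropylsilyl)oxy]phenyl}-5-methoxy-3-{[(triisopropylsilyl)oxy]methyl}-2,3-dihydro-1,4-benzodioxin-7-yl]prop-2-enenitrile | COc1cc([C@H]2Oc3cc(/C=C/C#N)cc(OC)c3O[C@@H]2CO[Si](C(C)C)(C(C)C)C(C)C)cc(O[Si](C(C)C)(C(C)C)C(C)C)c1O
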